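A small charge of starting material, in the amber run, gave less open dimer per ring at the last reading than the larger charge of the red run, so I reckoned the flasks by that ratio.

| flask | starting material | remark | time |
|---|---|---|---|
| amber | 0.074 M | run made earlier |  |
| red | 0.32 M | run made earlier |  |
| birch | 0.20 M |  | 6.0 h |
| cedar | 0.50 M |  | 6.0 h |
| alder | 0.30 M |  | 6.0 h |
| maple | 0.10 M |  | 6.0 h |
| larch | 0.15 M |  | 6.0 h |

| run | time / h | ring / % | open dimer / % |
|---|---|---|---|
| amber | 0.167 | 5 | 2 |
| amber | 0.500 | 17 | 8 |
| amber | 0.833 | 30 | 13 |
| amber | 1.33 | 42 | 16 |
| amber | 2.00 | 53 | 15 |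
| amber | 2.50 | 56 | 15 |
| amber | 3.00 | 62 | 13 |
| red | 0.167 | 8 | 16 |
| red | 0.500 | 15 | 28 |
| red | 0.833 | 22 | 35 |
| red | 1.33 | 31 | 41 |
| red | 2.00 | 38 | 39 |
| red | 2.50 | 41 | 36 |
| red | 3.00 | 43 | 36 |

(standard deviation of a reading: 1.5 percentage points)

* the flasks put in order of share of ring in all that became ring or open dimer or isomer of the product, best first, at 6.0 h (birch / cedar / alder / maple / larch)
* the share of ring in all that became ring or open dimer or isomer of the product of the flask you put first, at 6.0 h
* the share of ring in all that became ring or open dimer or isomer of the product of the flask you put last, at 6.0 h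

I built the flask up one process at a time. With the main step alone, starting material to ring, the share of ring stands at 100%. Adding the dimer, I took the dimer reading at 3.00 h, divided it by the ring reading and then by the charge, which gave 2.83 M⁻¹ in amber and 2.62 M⁻¹ in red; these values lie close, so I let the ratio go with the charge. To carry it to 6.0 h I went round twice on red, using the fall of dimer read from both runs after 1.33 h:

fall of dimer = 0.101 h⁻¹, so dimer in red at 6.0 h = 26.6%

first round, ring held at 43%: dimer per ring = 0.619

second round, ring given what dimer lost: ring = 52.4%, dimer per ring = 0.508

load = 1.58 M⁻¹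

This dimer load, the dimer per ring per unit of charge at the asked time, gives 86.3% for maple and 55.8% for cedar.

Isomer of the product was not among the readings. The remainder in red at 3.00 h was 21.0%, to be shared by starting material, isomer and decomposition product; I held it at that size and guessed a quarter of it to be isomer, which makes my estimate of isomer per ring 0.100. My selectivity, ring over ring plus dimer plus isomer, then falls with rising charge:

maple 79.5%, cedar 52.8%

The forecast gave maple > larch > birch > alder > cedar, with 76% for maple and 63% for cedar, on the ground that “More dilute flasks therefore give a better ring share”. Its low stood above mine.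

    starting material → decomposition product (k = 6.06 × 10⁻⁵ h⁻¹)
    starting material → ring (k = 0.450 h⁻¹)
    ring ⇌ isomer of the product (K = 0.860, k = 0.0208 h⁻¹)
    2 starting material ⇌ open dimer (K = 9.85 M⁻¹, k = 1.74 M⁻¹ h⁻¹)

The flasks came out maple > larch > birch > alder > cedar, with maple at 80.1% and cedar at 59.5%. With the dimer step struck out, both ways, maple stands at 92.1%. Cedar's own dimer and ring at 6.00 h give a load of 1.20 M⁻¹ against my 1.58 M⁻¹, and that load, put back into the same line, gives 58.8%. For a further flask like maple but charged with 0.25 M, my load gave 66.8%; the computed value is 69.7%.

The earlier runs and the new flask come from a simulation from invented constants; noise was put on by code.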